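# Proposed total synthesis of 2,5-dibromo-3,6-bis(2,3,5-tribromo-4-hydroxyphenoxy)benzene-1,4-diol (14)

## The problem

Target 14 is an achiral, symmetric bis(diaryl ether). Its central hydroquinone (ring B) carries two hydroxyls, two aryloxy groups and two bromines, each pair para. Each oxygen bridge leads to a 2,3,5-tribromo-4-hydroxyphenyl ring (rings A and C). There is no stereocentre, so the whole difficulty is regiochemical. Ring B is hexasubstituted, and each outer ring holds one bromine ortho to the ether oxygen and meta to the hydroxyl, the position that phenol-directed bromination reaches last. Making the two diaryl ether C–O bonds by coupling to a ring-B carbon flanked on both sides is the step that classical routes find hardest. Eight aryl C–Br bonds exclude alkyllithium reagents and catalytic hydrogenation once bromine is present. The bromohydroquinone of ring B is oxidised by Br2, or by air in base, to a quinone whose C–Br and C–OAr positions are open to nucleophiles. Bromine therefore has to arrive late, and ring B has to be masked while it arrives. The feature that allows a short route is the order of carbons around ring B: C1(OH)–C2(OAr)–C3(Br)–C4(OH)–C5(OAr)–C6(Br). The two C–OH carbons are para and each lies between a C–OAr and a C–Br carbon. This is the pattern of a p-quinone assembled from two CO (C1, C4) and two identical alkynes ArO–C≡C–X (C2–C3, C5–C6) joined head to tail, with X standing in for bromine.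

## Retrosynthesis

**14 from 13.** The two ring-B O–CH3 bonds are cut last. Ring B is kept as a dimethyl ether through the bromination, because a free ring-B hydroquinone would be oxidised by Br2 to a quinone whose oxygen would then deactivate the outer rings. Precursor 13 has the complete skeleton and all eight bromines. The forward step must cleave two hindered aryl methyl ethers without touching diaryl ether or C–Br bonds.

**13 from 12.** All eight C–Br bonds are cut together. The two on ring B go back to C–SiMe3, the six on rings A and C to C–H. Silicon fixes the ring-B positions exactly, since ipso-bromodesilylation of an arylsilane cannot wander. On the outer rings the free hydroxyl directs two bromines ortho to itself, and the third goes ortho to the ether oxygen. Carrying bromine through earlier steps would forbid n-BuLi and hydrogenolysis. Precursor 12 is halogen-free. The forward reaction must stop at three bromines on each outer ring.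

**12 from 11.** The two benzyl–oxygen bonds are cut. Benzyl is chosen for the outer phenols because methyl could not be told apart from the ring-B methyl ethers, and the outer hydroxyls must be free to direct bromination. Hydrogenolysis is allowed only because no bromine is present yet.

**11 from 9.** The two ring-B O–CH3 bonds are cut and the oxidation level is raised to the quinone (via hydroquinone 10). This is a protecting-group and redox adjustment. It turns the vinylsilane positions of quinone 9 into arylsilane positions, for which bromodesilylation is textbook chemistry.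

**9 from two molecules of 6 and two of 7.** This is the strategic cut: the four ring-B bonds C1–C2, C1–C6, C4–C3 and C4–C5. Quinone 9 falls into two molecules of silyl ynol ether 6 and two of carbon monoxide 7. Both diaryl ether oxygens are already bonded to their ring carbons before ring B exists, and silicon marks both future C–Br positions. The neighbouring cut, the two C–O bonds by addition–elimination on a tetrahaloquinone, is classical and is held in reserve as a fallback. It is not chosen because it builds nothing of ring B. The forward reaction must join the two alkynes head to tail and take up two CO, not one.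

**6 from 1 and 2.** The C–Si bond and the alkyne are cut back to dichlorovinyl ether 3 (via chloroalkyne 4 and acetylide 5). The O–C(vinyl) bond of 3 is cut back to 4-(benzyloxy)phenol 1 and trichloroethylene 2. Both starting materials are bulk chemicals, and the two steps are the standard dichlorovinyl ether route to ynol ethers.

## Roads not taken

**Alternative 1: ring B carried saturated and aromatised by bromine.** The cut removes the two ring-B C–Br bonds and the aromaticity of ring B. It leads to diketone A2, made from the pre-brominated phenol A3 and an α-halogenated cyclohexane-1,4-dione. In the forward key step, excess Br2 in acetic acid would α-brominate and dehydrobrominate A2, the enedione would tautomerise to the hydroquinone, and its two free positions would be brominated to give A1. One BBr3 step would then give 14.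

- Merits: every step is a known reaction type; the outer-ring bromines come in with A3, so there is no late regiochemical question on rings A and C; and only one step follows the key step.
- Weak points: in A2 each aryloxy group is β to a carbonyl across an acidic CH2, so acid or base can expel A3 and aromatise the ring without it. This threatens the preparation of A2, where a hindered, weakly nucleophilic phenoxide must displace a secondary α-halide while the electrophile can itself lose HX and aromatise. It also threatens the key step, which generates HBr.
- Comparison: this road is better in precedent and no longer in step count. Against that, the chosen plan never has a leaving group β to a carbonyl and never makes a ring-B C–O bond by substitution. The aryloxy groups sit on alkyne carbons before the ring exists, and the ring is formed directly at the quinone level.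

**Alternative 2: ring B by Moore cyclization of an alkynylcyclobutenone.** The cut is a single ring-B C–C bond, between a carbonyl carbon and an aryloxy-bearing carbon. It leads from bromoquinone A4 back to the 4-alkynyl-4-hydroxycyclobutenone A5. A5 would come from adding an aryloxyacetylide to a squarate-derived bromo(aryloxy)cyclobutenedione. On heating, A5 would open to an enynylketene that closes onto the aryloxy-bearing alkyne carbon and gives A4.

- Merits: the reaction class is established and metal-free, and the substitution pattern of ring B is fixed by connectivity, with no 2,5 versus 2,6 question.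
- Weak points: the key step makes only one bond. Four ring-B carbons are bought as squarate and adjusted one group at a time. The bromine on the cyclobutenedione is a vinylogous acyl bromide that the acetylide can attack in place of the carbonyl. The two halves of a symmetric target are made by different chemistry. A4 still lacks one ring-B bromine, and the sequence is linear and roughly twice as long.
- Comparison: this road is better in regiochemical certainty and precedent. The chosen plan offers convergence instead: four C–C bonds in one step from two molecules of one alkyne, using the symmetry of 14.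

**Alternative 3: outer rings by twofold Dötz benzannulation.** The cut removes three C–C bonds from each outer ring and leaves ring B as a bought, symmetric hexasubstituted benzene carried in the bis(pentacarbonylchromium) aryloxy(α-silylvinyl)carbene A7. In the forward key step, A7 would react at both ends with alkyne A8 to close both rings as 4-aryloxyphenols and give A6. Br2 would then convert A6 into 13 by four ipso-substitutions at silicon and two brominations ortho to the new hydroxyls.

- Merits: ring B is never in question; the annulation places the silyl group next to the new hydroxyl reliably; and silicon marks the bromine position ortho to the ether oxygen, so the last bromination is easier than in the chosen plan.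
- Weak points: aryloxycarbene complexes of a di-ortho-substituted, electron-poor phenol are hard to make and labile. Two stoichiometric zerovalent chromium centres are needed. Each of the two annulations competes with cyclopentannulation and furan formation. The route builds the two easy rings and buys the hard one.
- Comparison: this road is better in late-stage regiocontrol and equal in relying on a stoichiometric metal carbonyl. The chosen plan offers a single metal-mediated event, one commercial phenol as the only aromatic building block, and construction of ring B itself.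

Key step: step 3

Remark on the chemistry: 14 has no stereocentre and is treated as the neutral hexaphenol. The two ring carbonyl carbons formed in step 3 are counted as carbon monoxide 7, because the ligands of Fe(CO)5 exchange with the CO atmosphere under irradiation.

## Route

Step 1
Reactants: 1 4-(benzyloxy)phenol; 2 trichloroethylene
Product: 3 1-(benzyloxy)-4-{[(E)-1,2-dichloroethenyl]oxy}benzene
Conditions: K2CO3, DMF, 70 °C
Reagents that add atoms: none
Why: Base converts 2 into dichloroacetylene in situ and the phenoxide of 1 adds across it in anti fashion (vinylic substitution by elimination–addition), the standard preparation of aryl (E)-1,2-dichlorovinyl ethers; the benzyl ether is inert.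

Step 2
Reactants: 3 1-(benzyloxy)-4-{[(E)-1,2-dichloroethenyl]oxy}benzene
Product: 6 {[4-(benzyloxy)phenoxy]ethynyl}trimethylsilane, via chloroethynyl 4-(benzyloxy)phenyl ether 4 (not isolated), via lithium [4-(benzyloxy)phenoxy]acetylide 5 (not isolated)
Conditions: n-BuLi (2.2 equiv), THF, −78 to −40 °C; then Me3SiCl, −78 °C to rt
Reagents that add atoms: chlorotrimethylsilane, C[Si](C)(C)Cl
Why: Dichlorovinyl ether route to ynol ethers: the first equivalent of n-BuLi dehydrochlorinates 3 to 4, the second effects chlorine–lithium exchange to acetylide 5, and C-silylation gives 6; at −78 °C the benzyl ether is not deprotonated, and 6 should be purified on base-washed silica because silyl ynol ethers hydrate under acid.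

Step 3
Reactants: 6 {[4-(benzyloxy)phenoxy]ethynyl}trimethylsilane (two molecules); 7 carbon monoxide (two molecules)
Product: 9 2,5-bis[4-(benzyloxy)phenoxy]-3,6-bis(trimethylsilyl)-1,4-benzoquinone, via tricarbonyl(η4-quinone)iron complex 8 (not isolated)
Conditions: Fe(CO)5 (0.6 equiv per alkyne), CO (1 atm), hν (Pyrex, medium-pressure Hg lamp), toluene, 10 °C; then FeCl3·6H2O, MeCN, 0 °C
Reagents that add atoms: none
Why: Proposed new method: photolytic loss of CO from Fe(CO)5 should let one molecule of 6 bind zerovalent iron and couple with two carbonyl ligands to a ferracyclopentenedione (maleoyl complex); the second molecule of 6 then inserts into one iron–acyl bond, and C–C reductive elimination from the seven-membered ferracycle closes ring B as the η4-quinone complex 8, from which FeCl3 removes the iron (zerovalent iron becomes FeCl2, the CO ligands leave) to free 9. The closest known reaction type is the [2+2+1+1] cocyclisation of two alkynes and two CO to tricarbonyl(quinone)iron complexes on irradiation of Fe(CO)5, together with the Ru3(CO)12-catalysed hydroquinone synthesis from alkynes and CO; neither has been shown for silyl ynol ethers, and silylalkynes normally stop at the [2+2+1] cyclopentadienone complex, which the CO atmosphere is meant to disfavour. Ring B is closed by reductive elimination as a six-membered ring from four components, with four new C–C bonds, and no stereocentre is formed. The step needs head-to-tail incorporation, with aryloxy groups at C2 and C5. In the insertion the acyl group should go to the electrophilic, less hindered oxygen-bearing alkyne carbon and iron to the silicon-bearing carbon, and the acyl that migrates should be the vinylogous-ester acyl (the one attached to the silicon-bearing carbon of the first alkyne). Each carbonyl then ends between one C–OAr and one C–SiMe3 carbon, whereas the other mode would force the final reductive elimination to put two Me3Si-bearing carbons on one carbonyl. Aryl ynol ethers have no β-hydrogen for retro-ene loss of a ketene, which should help 6 survive the conditions.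

Step 4
Reactants: 9 2,5-bis[4-(benzyloxy)phenoxy]-3,6-bis(trimethylsilyl)-1,4-benzoquinone
Product: 11 1,4-bis[4-(benzyloxy)phenoxy]-2,5-dimethoxy-3,6-bis(trimethylsilyl)benzene, via bis(trimethylsilyl)hydroquinone 10 (not isolated)
Conditions: Na2S2O4, THF/H2O, rt; then MeI, K2CO3, DMF, 40 °C, under N2
Reagents that add atoms: iodomethane, CI
Why: Reductive methylation of a quinone: dithionite reduces 9 to hydroquinone 10 under neutral conditions, before any base is present that could displace the aryloxy groups of the quinone, and Williamson methylation of the crude diol gives 11; the methyl ethers hold ring B in a form that bromine cannot oxidise.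

Step 5
Reactants: 11 1,4-bis[4-(benzyloxy)phenoxy]-2,5-dimethoxy-3,6-bis(trimethylsilyl)benzene
Product: 12 4,4'-{[2,5-dimethoxy-3,6-bis(trimethylsilyl)-1,4-phenylene]bis(oxy)}diphenol
Conditions: H2 (1 atm), 10% Pd/C, EtOAc/EtOH, rt
Reagents that add atoms: none
Why: Hydrogenolysis of the two benzyl aryl ethers; aryl–silicon bonds, diaryl ethers and methyl ethers are inert, and the step is possible only because no bromine has been introduced yet.

Step 6
Reactants: 12 4,4'-{[2,5-dimethoxy-3,6-bis(trimethylsilyl)-1,4-phenylene]bis(oxy)}diphenol
Product: 13 1,4-dibromo-2,5-dimethoxy-3,6-bis(2,3,5-tribromo-4-hydroxyphenoxy)benzene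
Conditions: Br2 (8.2 equiv), AcOH/CH2Cl2, 0 to 40 °C
Reagents that add atoms: bromine, BrBr
Why: Eightfold electrophilic aromatic substitution: ipso-bromodesilylation at the two ring-B C–SiMe3 carbons, and on each outer ring bromination at both positions ortho to the free hydroxyl and then at one position ortho to the ether oxygen (also ortho and para to the bromines already present). The last C–H of each outer ring is further deactivated by the new meta bromine and shielded by ring B, so substitution should stop at three bromines per ring; ring B, a fully substituted dimethyl ether, cannot be oxidised to a quinone.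

Step 7
Reactants: 13 1,4-dibromo-2,5-dimethoxy-3,6-bis(2,3,5-tribromo-4-hydroxyphenoxy)benzene
Product: 14 2,5-dibromo-3,6-bis(2,3,5-tribromo-4-hydroxyphenoxy)benzene-1,4-diol
Conditions: BBr3 (6 equiv), CH2Cl2, −78 °C to rt; then H2O
Reagents that add atoms: none
Why: BBr3 cleavage of the two ring-B aryl methyl ethers (Lewis adduct, then attack of bromide on methyl), the usual last step for hydroxylated polybrominated diphenyl ethers; diaryl ether and aryl C–Br bonds are untouched, and the acidic, non-oxidising work-up keeps ring B as the hydroquinone.

## Compound list

1 | 4-(benzyloxy)phenol | Oc1ccc(OCc2ccccc2)cc1 | starting material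
2 | trichloroethylene | ClC=C(Cl)Cl | starting material
3 | 1-(benzyloxy)-4-{[(E)-1,2-dichloroethenyl]oxy}benzene | c1ccccc1COc1ccc(O/C(Cl)=C\Cl)cc1 | intermediate
4 | 1-(benzyloxy)-4-[(chloroethynyl)oxy]benzene | ClC#COc1ccc(OCc2ccccc2)cc1 | intermediate (not isolated)
5 | lithium [4-(benzyloxy)phenoxy]acetylide | [Li]C#COc1ccc(OCc2ccccc2)cc1 | intermediate (not isolated)
6 | {[4-(benzyloxy)phenoxy]ethynyl}trimethylsilane | C[Si](C)(C)C#COc1ccc(OCc2ccccc2)cc1 | intermediate
7 | carbon monoxide | [C-]#[O+] | starting material
8 | tricarbonyl{η4-2,5-bis[4-(benzyloxy)phenoxy]-3,6-bis(trimethylsilyl)-1,4-benzoquinone}iron | O=C1C(Oc2ccc(OCc3ccccc3)cc2)=C([Si](C)(C)C)C(=O)C(Oc2ccc(OCc3ccccc3)cc2)=C1[Si](C)(C)C.[Fe].[C-]#[O+].[C-]#[O+].[C-]#[O+] | intermediate (not isolated)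
9 | 2,5-bis[4-(benzyloxy)phenoxy]-3,6-bis(trimethylsilyl)cyclohexa-2,5-diene-1,4-dione | O=C1C(Oc2ccc(OCc3ccccc3)cc2)=C([Si](C)(C)C)C(=O)C(Oc2ccc(OCc3ccccc3)cc2)=C1[Si](C)(C)C | intermediate
10 | 2,5-bis[4-(benzyloxy)phenoxy]-3,6-bis(trimethylsilyl)benzene-1,4-diol | Oc1c(Oc2ccc(OCc3ccccc3)cc2)c([Si](C)(C)C)c(O)c(Oc2ccc(OCc3ccccc3)cc2)c1[Si](C)(C)C | intermediate (not isolated)
11 | 1,4-bis[4-(benzyloxy)phenoxy]-2,5-dimethoxy-3,6-bis(trimethylsilyl)benzene | COc1c(Oc2ccc(OCc3ccccc3)cc2)c([Si](C)(C)C)c(OC)c(Oc2ccc(OCc3ccccc3)cc2)c1[Si](C)(C)C | intermediate
12 | 4,4'-{[2,5-dimethoxy-3,6-bis(trimethylsilyl)-1,4-phenylene]bis(oxy)}diphenol | COc1c(Oc2ccc(O)cc2)c([Si](C)(C)C)c(OC)c(Oc2ccc(O)cc2)c1[Si](C)(C)C | intermediate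
13 | 1,4-dibromo-2,5-dimethoxy-3,6-bis(2,3,5-tribromo-4-hydroxyphenoxy)benzene | COc1c(Oc2cc(Br)c(O)c(Br)c2Br)c(Br)c(OC)c(Oc2cc(Br)c(O)c(Br)c2Br)c1Br | intermediate
14 | 2,5-dibromo-3,6-bis(2,3,5-tribromo-4-hydroxyphenoxy)benzene-1,4-diol | Oc1c(Br)cc(Oc2c(O)c(Br)c(Oc3cc(Br)c(O)c(Br)c3Br)c(O)c2Br)c(Br)c1Br | target

## Step count and least certain steps

Total step count: 7. Longest linear sequence: 7 steps, from 1 to 14.

**Step 3 (key step, proposed new method).**
- Most likely failure: diversion of the alkyne into [2+2+1] cyclisation, which takes up one CO and gives cyclopentadienone iron complexes. This is the usual outcome for silylalkynes, because two bulky silyl groups beside the metal favour a ferracyclopentadiene. Head-to-head incorporation to the 2,6-bis(aryloxy) isomer and light-induced oligomerisation of the electron-rich ynol ether are the next risks.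
- Fallback (known chemistry): setting out from 1, two equivalents of its phenoxide (K2CO3, MeCN, 0 °C to rt) would be added to purchased tetrabromo-1,4-benzoquinone (bromanil, O=C1C(Br)=C(Br)C(=O)C(Br)=C1Br). Twofold addition–elimination should give 2,5-bis[4-(benzyloxy)phenoxy]-3,6-dibromo-1,4-benzoquinone F1. The 2,5-pattern follows because the first aryloxy group deactivates the positions conjugated to it. Na2S2O4 would reduce F1 to 2,5-bis[4-(benzyloxy)phenoxy]-3,6-dibromobenzene-1,4-diol F2, and MeI/K2CO3 would give 1,4-bis[4-(benzyloxy)phenoxy]-2,5-dibromo-3,6-dimethoxybenzene F3. Hydrogenolysis is now excluded by the C–Br bonds, so BCl3 with pentamethylbenzene at −78 °C would remove the benzyl groups to give 4,4'-[(2,5-dibromo-3,6-dimethoxy-1,4-phenylene)bis(oxy)]diphenol F4. Br2 (6 equiv) in AcOH would then brominate the outer rings, and the route is rejoined at 13.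

**Step 6.**
- Most likely failure: stalling before the third substitution on each outer ring. That position, ortho to the ether oxygen, is far less activated than the other sites. Forcing it may start ipso attack para to the hydroxyl, with cleavage of the diaryl ether, or a fourth bromination. Protodesilylation of ring B by the HBr formed may precede ipso-bromination; this is harmless only if C–H bromination at that site then follows.
- Fallback: the order of bromine introduction would be reversed, setting out from 12. Acetylation (Ac2O, pyridine) would give [2,5-dimethoxy-3,6-bis(trimethylsilyl)-1,4-phenylene]bis(oxy-4,1-phenylene) diacetate F5, in which the ether oxygen is the strongest donor on each outer ring. Br2 (4 equiv) would then give (2,5-dibromo-3,6-dimethoxy-1,4-phenylene)bis[oxy(3-bromo-4,1-phenylene)] diacetate F6, by ipso-substitution on ring B and one bromination ortho to each ether oxygen. Methanolysis (K2CO3, MeOH) would free 4,4'-[(2,5-dibromo-3,6-dimethoxy-1,4-phenylene)bis(oxy)]bis(3-bromophenol) F7. Br2 (4 equiv), now needed only ortho to the hydroxyls, would return the route to 13.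

**Step 4.**
- Most likely failure: incomplete O-methylation, because each ring-B oxygen is flanked by SiMe3 and an aryloxy group. Re-oxidation of the electron-rich hydroquinone dianion by air during the slow alkylation is the accompanying risk.
- Fallback: setting out from 9 and passing through 10 as before, the diol would be acylated with the more reactive Ac2O/pyridine/DMAP to give 2,5-bis[4-(benzyloxy)phenoxy]-3,6-bis(trimethylsilyl)-1,4-phenylene diacetate F8. Hydrogenolysis (H2, Pd/C) would give 2,5-bis(4-hydroxyphenoxy)-3,6-bis(trimethylsilyl)-1,4-phenylene diacetate F9. Br2 (8 equiv) would give 2,5-dibromo-3,6-bis(2,3,5-tribromo-4-hydroxyphenoxy)-1,4-phenylene diacetate F10. Acid-catalysed methanolysis (HCl, MeOH) would remove the acetates and reach the route again at 14.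

## Further compounds

F1 | step 3 | 2,5-bis[4-(benzyloxy)phenoxy]-3,6-dibromocyclohexa-2,5-diene-1,4-dione | O=C1C(Oc2ccc(OCc3ccccc3)cc2)=C(Br)C(=O)C(Oc2ccc(OCc3ccccc3)cc2)=C1Br
F2 | step 3 | 2,5-bis[4-(benzyloxy)phenoxy]-3,6-dibromobenzene-1,4-diol | Oc1c(Oc2ccc(OCc3ccccc3)cc2)c(Br)c(O)c(Oc2ccc(OCc3ccccc3)cc2)c1Br
F3 | step 3 | 1,4-bis[4-(benzyloxy)phenoxy]-2,5-dibromo-3,6-dimethoxybenzene | COc1c(Oc2ccc(OCc3ccccc3)cc2)c(Br)c(OC)c(Oc2ccc(OCc3ccccc3)cc2)c1Br
F4 | step 3 | 4,4'-[(2,5-dibromo-3,6-dimethoxy-1,4-phenylene)bis(oxy)]diphenol | COc1c(Oc2ccc(O)cc2)c(Br)c(OC)c(Oc2ccc(O)cc2)c1Br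
F5 | step 6 | [2,5-dimethoxy-3,6-bis(trimethylsilyl)-1,4-phenylene]bis(oxy-4,1-phenylene) diacetate | COc1c(Oc2ccc(OC(C)=O)cc2)c([Si](C)(C)C)c(OC)c(Oc2ccc(OC(C)=O)cc2)c1[Si](C)(C)C
F6 | step 6 | (2,5-dibromo-3,6-dimethoxy-1,4-phenylene)bis[oxy(3-bromo-4,1-phenylene)] diacetate | COc1c(Oc2ccc(OC(C)=O)cc2Br)c(Br)c(OC)c(Oc2ccc(OC(C)=O)cc2Br)c1Br
F7 | step 6 | 4,4'-[(2,5-dibromo-3,6-dimethoxy-1,4-phenylene)bis(oxy)]bis(3-bromophenol) | COc1c(Oc2ccc(O)cc2Br)c(Br)c(OC)c(Oc2ccc(O)cc2Br)c1Br
F8 | step 4 | 2,5-bis[4-(benzyloxy)phenoxy]-3,6-bis(trimethylsilyl)-1,4-phenylene diacetate | CC(=O)Oc1c(Oc2ccc(OCc3ccccc3)cc2)c([Si](C)(C)C)c(OC(C)=O)c(Oc2ccc(OCc3ccccc3)cc2)c1[Si](C)(C)C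
F9 | step 4 | 2,5-bis(4-hydroxyphenoxy)-3,6-bis(trimethylsilyl)-1,4-phenylene diacetate | CC(=O)Oc1c(Oc2ccc(O)cc2)c([Si](C)(C)C)c(OC(C)=O)c(Oc2ccc(O)cc2)c1[Si](C)(C)C
F10 | step 4 | 2,5-dibromo-3,6-bis(2,3,5-tribromo-4-hydroxyphenoxy)-1,4-phenylene diacetate | CC(=O)Oc1c(Oc2cc(Br)c(O)c(Br)c2Br)c(Br)c(OC(C)=O)c(Oc2cc(Br)c(O)c(Br)c2Br)c1Br
A1 | alternative 1 | 2,5-dibromo-3,6-bis(2,3,5-tribromo-4-methoxyphenoxy)benzene-1,4-diol | Oc1c(Br)c(Oc2cc(Br)c(OC)c(Br)c2Br)c(O)c(Br)c1Oc1cc(Br)c(OC)c(Br)c1Br
A2 | alternative 1 | 2,5-bis(2,3,5-tribromo-4-methoxyphenoxy)cyclohexane-1,4-dione (cis/trans mixture) | O=C1CC(Oc2cc(Br)c(OC)c(Br)c2Br)C(=O)CC1Oc1cc(Br)c(OC)c(Br)c1Br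
A3 | alternative 1 | 2,3,5-tribromo-4-methoxyphenol | COc1c(Br)cc(O)c(Br)c1Br
A4 | alternative 2 | 2-bromo-3,6-bis(4-methoxyphenoxy)cyclohexa-2,5-diene-1,4-dione | O=C1C(Br)=C(Oc2ccc(OC)cc2)C(=O)C=C1Oc1ccc(OC)cc1
A5 | alternative 2 | 2-bromo-4-hydroxy-3-(4-methoxyphenoxy)-4-[(4-methoxyphenoxy)ethynyl]cyclobut-2-en-1-one (racemic) | O=C1C(Br)=C(Oc2ccc(OC)cc2)C1(O)C#COc1ccc(OC)cc1
A6 | alternative 3 | 1,4-dibromo-2,5-dimethoxy-3,6-bis[4-hydroxy-2,5-bis(trimethylsilyl)phenoxy]benzene | COc1c(Br)c(Oc2cc([Si](C)(C)C)c(O)cc2[Si](C)(C)C)c(OC)c(Br)c1Oc1cc([Si](C)(C)C)c(O)cc1[Si](C)(C)C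
A7 | alternative 3 | {(2,5-dibromo-3,6-dimethoxy-1,4-phenylene)bis[oxy(1-(trimethylsilyl)ethenyl)methylidene]}bis(pentacarbonylchromium) | COc1c(Br)c(OC(=[Cr](=C=O)(=C=O)(=C=O)(=C=O)=C=O)C(=C)[Si](C)(C)C)c(OC)c(Br)c1OC(=[Cr](=C=O)(=C=O)(=C=O)(=C=O)=C=O)C(=C)[Si](C)(C)C
A8 | alternative 3 | ethynyltrimethylsilane | C#C[Si](C)(C)C
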